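A direct plan would benzylate 2,3,4-trihydroxyacetophenone A1, brominate C5, exchange bromide for methoxide under copper catalysis and benzylate again to reach the fully protected acetophenone A2.
It would condense A2 with 3-benzyloxy-4,5-dimethoxybenzaldehyde A3 to chalcone A4, rearrange A4 with Tl(NO3)3 in methanol to the β-keto acetal A5, then hydrogenolyse and close ring C with acid.
Weak point (a): the oxidative 1,2-aryl shift A4 to A5 would consume a full equivalent of toxic trivalent thallium and would have to move the crowded aryl group that came from A3 in a substrate that offers the oxidant several other electron-rich sites.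
Weak point (b): the four steps from A1 to A2 (protect, brominate, methoxylate, reprotect) would form no bond of the skeleton and would only decorate a purchased ring A.
Weak point (c): the final hydrogenolysis would expose an air-sensitive trihydroxyaryl ketone before ring C is closed, so the most fragile intermediate would appear at the very end.

**Retrosynthetic overview**
- Last step: BCl3 removes three isopropyl ethers (O7, O8, O3'), so the free phenols appear only after the chromone is closed.
- Ring C: the O1–C2 and C2–C3 bonds come from a 2-hydroxydeoxybenzoin and Me2NCH(OMe)2, in the same flask as ring A.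
- Ring A is made, not bought: the four contiguous oxygen atoms on C6, C7, C8 and C8a (OMe, OH, OH and ring oxygen O1) are the four oxygens of diisopropyl squarate, and C5 and C4a are a vinyl unit. Thermal ring opening of a 4-alkenyl-4-methoxycyclobutenone and 6π closure form the C4a–C8a bond.
- Precursor of the key step: squarate plus an (E)-stannylvinyllithium (C5–C6 bond), O-methylation, then acylative Stille coupling with the ring B arylacetyl chloride (C4–C4a bond).
- Ring order is B (bought), A, C. There is no aryl migration, no thallium and no bromination, methoxylation or reprotection on ring A, because the ring construction itself places H, OMe, OR, OR, OH and the acyl group.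

Key step: step 6

Remark: atom labels follow chromen-4-one numbering (ring A: C4a, C5–C8, C8a; ring C: O1, C2–C4; ring B primed). The three starting materials are taken as catalogue chemicals. The target has no stereocentre; every stereocentre of an intermediate is racemic and is erased later.

Step 1
Reactants: 1 3-hydroxy-4,5-dimethoxybenzaldehyde
Product: 2 3-isopropoxy-4,5-dimethoxybenzaldehyde
Conditions: 2-bromopropane (1.5 equiv), K2CO3 (2 equiv), DMF, 60 °C
Reagents that add atoms: 2-bromopropane, CC(C)Br
Why: Williamson etherification of the only phenol installs an isopropyl ether that matches the squarate esters, so that one reagent removes all three at the end.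

Step 2
Reactants: 2 3-isopropoxy-4,5-dimethoxybenzaldehyde
Product: 3 2-(3-isopropoxy-4,5-dimethoxyphenyl)acetonitrile
Conditions: TosMIC (1.3 equiv), t-BuOK (2.5 equiv), DME, −40 °C, 1 h; then MeOH, 70 °C, 30 min
Reagents that add atoms: p-toluenesulfonylmethyl isocyanide (TosMIC), Cc1ccc(cc1)S(=O)(=O)C[N+]#[C-]
Why: van Leusen reductive cyanation, in which the TosMIC anion adds to the aldehyde, the oxazoline anion opens to an N-formyl enamide and methanol removes formate and sulfinate to leave the one-carbon-homologated nitrile, the cold first stage holding back oxazole formation.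

Step 3
Reactants: 3 2-(3-isopropoxy-4,5-dimethoxyphenyl)acetonitrile
Product: 4 2-(3-isopropoxy-4,5-dimethoxyphenyl)acetic acid
Conditions: NaOH (20% aq.), EtOH, reflux; then HCl to pH 2
Reagents that add atoms: sodium hydroxide, [Na+].[OH-]; water, O
Why: base hydrolysis of the nitrile through the amide gives the arylacetic acid, and the aryl alkyl ethers are inert to hydroxide.

Step 4
Reactants: 5 3,4-diisopropoxycyclobut-3-ene-1,2-dione (diisopropyl squarate); 6 (E)-1,2-bis(tributylstannyl)ethene
Product: 9 4-methoxy-2,3-diisopropoxy-4-[(E)-2-(tributylstannyl)ethenyl]cyclobut-2-en-1-one, via stannylvinyllithium 7 (not isolated), via lithium alkoxide 8 (not isolated)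
Conditions: 6, n-BuLi (1.0 equiv), THF, −78 °C, 1 h; add to 5, THF, −78 °C; MeOTf (1.5 equiv), −78 to 0 °C
Reagents that add atoms: methyl trifluoromethanesulfonate, COS(=O)(=O)C(F)(F)F
Why: tin–lithium exchange on one stannyl group gives the (E)-stannylvinyllithium, which adds 1,2 to one of the two equivalent carbonyl groups of the squarate, and O-methylation of the tertiary alkoxide fixes the oxygen that becomes the 6-methoxy group; the quaternary centre is racemic and is erased in step 6.

Step 5
Reactants: 4 2-(3-isopropoxy-4,5-dimethoxyphenyl)acetic acid; 9 4-methoxy-2,3-diisopropoxy-4-[(E)-2-(tributylstannyl)ethenyl]cyclobut-2-en-1-one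
Product: 11 4-[(1E)-4-(3-isopropoxy-4,5-dimethoxyphenyl)-3-oxobut-1-en-1-yl]-4-methoxy-2,3-diisopropoxycyclobut-2-en-1-one, via arylacetyl chloride 10 (not isolated)
Conditions: 4, (COCl)2 (1.2 equiv), DMF (cat.), CH2Cl2, 0 °C to rt, evaporate; then 9, BnPdCl(PPh3)2 (3 mol %), CHCl3, 40 °C, dark
Reagents that add atoms: none
Why: Stille acylation of the vinylstannane by the acid chloride under palladium catalysis joins C4 to the future C4a with retention of the E geometry, at a temperature below the ring opening of the cyclobutenone, and any ring opening that does set in only anticipates step 6.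

Step 6
Reactants: 11 4-[(1E)-4-(3-isopropoxy-4,5-dimethoxyphenyl)-3-oxobut-1-en-1-yl]-4-methoxy-2,3-diisopropoxycyclobut-2-en-1-one
Product: 16 7,8-diisopropoxy-3-(3-isopropoxy-4,5-dimethoxyphenyl)-6-methoxy-4H-chromen-4-one, via dienylketene 12 (not isolated), via cyclohexadienone 13 (not isolated), via deoxybenzoin 14 (not isolated), via enaminone 15 (not isolated)
Conditions: PhMe (degassed, 0.02 M), 110 °C, 2 h; then Me2NCH(OMe)2 (3 equiv), 100 °C, 4 h
Reagents that add atoms: N,N-dimethylformamide dimethyl acetal, COC(OC)N(C)C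
Why: Thermal conrotatory 4π ring opening of the cyclobutenone, in which the 4-methoxy group turns outward and so places the alkenyl group cis to the ketene, should give dienylketene 12, whose disrotatory 6π electrocyclisation joins the ketene carbon (C8a) to the acyl-bearing alkene carbon (C4a) and whose enolisation aromatises ring A to phenol 14; the closest known reaction is the Moore rearrangement of 4-alkenyl-4-alkoxycyclobutenones to hydroquinone monoethers. Ring A thus closes by 6π electrocyclisation and carries, without any choice of site, OMe on C6 (carbinol oxygen), OiPr on C7 and C8 (squarate esters), OH on C8a (ketene oxygen), H on C5 and the acyl chain on C4a. Me2NCH(OMe)2 is added only after the ketene is consumed, because the methanol it releases would add to the ketene; it condenses at the doubly activated CH2 of 14 to enaminone 15, as in the standard conversion of 2-hydroxydeoxybenzoins into isoflavones. Ring C then closes by 6-endo addition of the ortho phenol oxygen to the β-carbon of the enaminone (O1–C2 bond) and loss of dimethylamine. The step needs the E alkene (acyl group outward in the electrocyclisation, secured by step 5) and a single free phenol ortho to the ketone (secured by the squarate mapping); the sp3 centre of 13 is lost on aromatisation, so no stereocentre remains.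

Step 7
Reactants: 16 7,8-diisopropoxy-3-(3-isopropoxy-4,5-dimethoxyphenyl)-6-methoxy-4H-chromen-4-one
Product: 17 7,8-dihydroxy-3-(3-hydroxy-4,5-dimethoxyphenyl)-6-methoxy-4H-chromen-4-one
Conditions: BCl3 (1 M in CH2Cl2, 6 equiv), CH2Cl2, −78 to 0 °C; MeOH quench, aq. work-up under N2
Reagents that add atoms: none
Why: BCl3 cleaves the three secondary-alkyl aryl ethers through ion-pair (SN1-like) collapse to 2-chloropropane much faster than it attacks aryl methyl ethers, none of which lies next to the C4 carbonyl, and the chromone is inert, so the three phenols appear only in the last operation.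

**Compound list**
1 | 3-hydroxy-4,5-dimethoxybenzaldehyde | COc1cc(C=O)cc(O)c1OC | starting material
2 | 3-isopropoxy-4,5-dimethoxybenzaldehyde | COc1cc(C=O)cc(OC(C)C)c1OC | intermediate
3 | 2-(3-isopropoxy-4,5-dimethoxyphenyl)acetonitrile | COc1cc(CC#N)cc(OC(C)C)c1OC | intermediate
4 | 2-(3-isopropoxy-4,5-dimethoxyphenyl)acetic acid | COc1cc(CC(=O)O)cc(OC(C)C)c1OC | intermediate
5 | 3,4-diisopropoxycyclobut-3-ene-1,2-dione (diisopropyl squarate) | CC(C)OC1=C(OC(C)C)C(=O)C1=O | starting material
6 | (E)-1,2-bis(tributylstannyl)ethene | CCCC[Sn](CCCC)(CCCC)/C=C/[Sn](CCCC)(CCCC)CCCC | starting material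
7 | [(E)-2-(tributylstannyl)ethenyl]lithium (not isolated) | [Li]/C=C/[Sn](CCCC)(CCCC)CCCC | intermediate
8 | lithium 4-oxo-2,3-diisopropoxy-1-[(E)-2-(tributylstannyl)ethenyl]cyclobut-2-en-1-olate (racemic, not isolated) | CC(C)OC1=C(OC(C)C)C([O-])(/C=C/[Sn](CCCC)(CCCC)CCCC)C1=O.[Li+] | intermediate
9 | 4-methoxy-2,3-diisopropoxy-4-[(E)-2-(tributylstannyl)ethenyl]cyclobut-2-en-1-one (racemic) | CC(C)OC1=C(OC(C)C)C(OC)(/C=C/[Sn](CCCC)(CCCC)CCCC)C1=O | intermediate
10 | 2-(3-isopropoxy-4,5-dimethoxyphenyl)acetyl chloride (not isolated) | COc1cc(CC(=O)Cl)cc(OC(C)C)c1OC | intermediate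
11 | 4-[(1E)-4-(3-isopropoxy-4,5-dimethoxyphenyl)-3-oxobut-1-en-1-yl]-4-methoxy-2,3-diisopropoxycyclobut-2-en-1-one (racemic) | CC(C)OC1=C(OC(C)C)C(OC)(/C=C/C(=O)Cc2cc(OC)c(OC)c(OC(C)C)c2)C1=O | intermediate
12 | (3Z,5E)-8-(3-isopropoxy-4,5-dimethoxyphenyl)-4-methoxy-2,3-diisopropoxyocta-1,3,5-triene-1,7-dione (dienylketene, not isolated) | O=C=C(OC(C)C)/C(OC(C)C)=C(OC)\C=C\C(=O)Cc1cc(OC)c(OC)c(OC(C)C)c1 | intermediate
13 | 6-[2-(3-isopropoxy-4,5-dimethoxyphenyl)acetyl]-4-methoxy-2,3-diisopropoxycyclohexa-2,4-dien-1-one (racemic, not isolated) | O=C1C(OC(C)C)=C(OC(C)C)C(OC)=CC1C(=O)Cc2cc(OC)c(OC)c(OC(C)C)c2 | intermediate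
14 | 1-(2-hydroxy-3,4-diisopropoxy-5-methoxyphenyl)-2-(3-isopropoxy-4,5-dimethoxyphenyl)ethan-1-one (not isolated) | COc1cc(C(=O)Cc2cc(OC)c(OC)c(OC(C)C)c2)c(O)c(OC(C)C)c1OC(C)C | intermediate
15 | 3-(dimethylamino)-1-(2-hydroxy-3,4-diisopropoxy-5-methoxyphenyl)-2-(3-isopropoxy-4,5-dimethoxyphenyl)prop-2-en-1-one (alkene geometry not defined, not isolated) | COc1cc(C(=O)C(=CN(C)C)c2cc(OC)c(OC)c(OC(C)C)c2)c(O)c(OC(C)C)c1OC(C)C | intermediate
16 | 7,8-diisopropoxy-3-(3-isopropoxy-4,5-dimethoxyphenyl)-6-methoxy-4H-chromen-4-one | COc1cc2c(=O)c(-c3cc(OC)c(OC)c(OC(C)C)c3)coc2c(OC(C)C)c1OC(C)C | intermediate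
17 | 7,8-dihydroxy-3-(3-hydroxy-4,5-dimethoxyphenyl)-6-methoxy-4H-chromen-4-one | COc1cc2c(=O)c(-c3cc(O)c(OC)c(OC)c3)coc2c(O)c1O | target

**Step count and risk**
Total steps: 7. Longest linear sequence: 6 (steps 1, 2, 3, 5, 6, 7).

Step 5 (acylative Stille coupling). The arylacetyl–palladium intermediate may lose CO to a benzyl–palladium species, the acid chloride may be consumed as a ketene, and traces of HCl may strip tin from 9. The fallback makes the same C4–C4a bond by a three-component carbonylative coupling, in which CO pressure drives a benzyl–palladium species back to the acyl complex. It sets out from aldehyde 2 and stannane 9. Reduction of 2 (NaBH4, MeOH, 0 °C) should give (3-isopropoxy-4,5-dimethoxyphenyl)methanol F1, and SOCl2 (CH2Cl2, 0 °C) should convert it into 5-(chloromethyl)-1-isopropoxy-2,3-dimethoxybenzene F2. F2, stannane 9 and CO (3 atm) with BnPdCl(PPh3)2 in THF at 45 °C should then give enone 11, where the fallback comes back to the route.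

Step 6 (thermal cascade). The acceptor-substituted alkene terminus may slow the 6π closure, so that the dienylketene is diverted into dimers or adducts, or the enone may decompose on heating. The fallback carries C4 through the ring formation at the alcohol oxidation level, the substrate class on which this rearrangement is best established. It sets out from stannane 9 and nitrile 3. I2 (CH2Cl2, 0 °C) should convert 9 into 4-[(E)-2-iodoethenyl]-4-methoxy-2,3-diisopropoxycyclobut-2-en-1-one F3. iBu2AlH (PhMe, −78 °C; aq. tartaric acid) should reduce 3 to 2-(3-isopropoxy-4,5-dimethoxyphenyl)acetaldehyde F4. Nozaki–Hiyama–Kishi coupling of F3 and F4 (CrCl2, NiCl2 cat., DMF, rt), in which the vinylchromium species adds to the aldehyde and not to the ring ketone, should give 4-[(1E)-3-hydroxy-4-(3-isopropoxy-4,5-dimethoxyphenyl)but-1-en-1-yl]-4-methoxy-2,3-diisopropoxycyclobut-2-en-1-one F5. Thermolysis of F5 (PhMe, 110 °C) should give 6-[1-hydroxy-2-(3-isopropoxy-4,5-dimethoxyphenyl)ethyl]-2,3-diisopropoxy-4-methoxyphenol F6. MnO2 (CH2Cl2, rt) should oxidise the benzylic alcohol of F6 to deoxybenzoin 14. The fallback comes back to the route here; 14 takes up Me2NCH(OMe)2 as in the second stage of step 6 to give 16.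

Step 4 (addition and O-methylation). The hindered tertiary alkoxide may be methylated incompletely, or may revert or open its ring before it is trapped. The fallback leaves the carbinol free and places the methyl group after both rings exist, when O6 is the only free phenol. It sets out from alkoxide 8. Quenching 8 with aq. NH4Cl at −78 °C should give 4-hydroxy-2,3-diisopropoxy-4-[(E)-2-(tributylstannyl)ethenyl]cyclobut-2-en-1-one F7. Acylation of F7 with acid chloride 10 as in step 5 should give 4-hydroxy-4-[(1E)-4-(3-isopropoxy-4,5-dimethoxyphenyl)-3-oxobut-1-en-1-yl]-2,3-diisopropoxycyclobut-2-en-1-one F8. Thermolysis of F8 under N2 as in step 6 should give 1-(2,5-dihydroxy-3,4-diisopropoxyphenyl)-2-(3-isopropoxy-4,5-dimethoxyphenyl)ethan-1-one F9. Me2NCH(OMe)2 in the same flask should close ring C to 6-hydroxy-7,8-diisopropoxy-3-(3-isopropoxy-4,5-dimethoxyphenyl)-4H-chromen-4-one F10; any O-methylation of the 6-hydroxyl by this reagent only anticipates the next operation. MeI and K2CO3 in acetone should methylate F10 to 16, where the fallback comes back to the route.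

**Further compounds**
F1 | step 5 | (3-isopropoxy-4,5-dimethoxyphenyl)methanol | COc1cc(CO)cc(OC(C)C)c1OC
F2 | step 5 | 5-(chloromethyl)-1-isopropoxy-2,3-dimethoxybenzene | COc1cc(CCl)cc(OC(C)C)c1OC
F3 | step 6 | 4-[(E)-2-iodoethenyl]-4-methoxy-2,3-diisopropoxycyclobut-2-en-1-one (racemic) | CC(C)OC1=C(OC(C)C)C(OC)(/C=C/I)C1=O
F4 | step 6 | 2-(3-isopropoxy-4,5-dimethoxyphenyl)acetaldehyde | COc1cc(CC=O)cc(OC(C)C)c1OC
F5 | step 6 | 4-[(1E)-3-hydroxy-4-(3-isopropoxy-4,5-dimethoxyphenyl)but-1-en-1-yl]-4-methoxy-2,3-diisopropoxycyclobut-2-en-1-one (mixture of racemic diastereomers) | CC(C)OC1=C(OC(C)C)C(OC)(/C=C/C(O)Cc2cc(OC)c(OC)c(OC(C)C)c2)C1=O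
F6 | step 6 | 6-[1-hydroxy-2-(3-isopropoxy-4,5-dimethoxyphenyl)ethyl]-2,3-diisopropoxy-4-methoxyphenol (racemic) | COc1cc(C(O)Cc2cc(OC)c(OC)c(OC(C)C)c2)c(O)c(OC(C)C)c1OC(C)C
F7 | step 4 | 4-hydroxy-2,3-diisopropoxy-4-[(E)-2-(tributylstannyl)ethenyl]cyclobut-2-en-1-one (racemic) | CC(C)OC1=C(OC(C)C)C(O)(/C=C/[Sn](CCCC)(CCCC)CCCC)C1=O
F8 | step 4 | 4-hydroxy-4-[(1E)-4-(3-isopropoxy-4,5-dimethoxyphenyl)-3-oxobut-1-en-1-yl]-2,3-diisopropoxycyclobut-2-en-1-one (racemic) | CC(C)OC1=C(OC(C)C)C(O)(/C=C/C(=O)Cc2cc(OC)c(OC)c(OC(C)C)c2)C1=O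
F9 | step 4 | 1-(2,5-dihydroxy-3,4-diisopropoxyphenyl)-2-(3-isopropoxy-4,5-dimethoxyphenyl)ethan-1-one | O=C(Cc1cc(OC)c(OC)c(OC(C)C)c1)c1cc(O)c(OC(C)C)c(OC(C)C)c1O
F10 | step 4 | 6-hydroxy-7,8-diisopropoxy-3-(3-isopropoxy-4,5-dimethoxyphenyl)-4H-chromen-4-one | Oc1cc2c(=O)c(-c3cc(OC)c(OC)c(OC(C)C)c3)coc2c(OC(C)C)c1OC(C)C
A1 | direct plan | 1-(2,3,4-trihydroxyphenyl)ethan-1-one | CC(=O)c1ccc(O)c(O)c1O
A2 | direct plan | 1-[2,3,4-tris(benzyloxy)-5-methoxyphenyl]ethan-1-one | CC(=O)c1cc(OC)c(OCc2ccccc2)c(OCc2ccccc2)c1OCc1ccccc1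
A3 | direct plan | 3-(benzyloxy)-4,5-dimethoxybenzaldehyde | COc1cc(C=O)cc(OCc2ccccc2)c1OC
A4 | direct plan | (E)-3-[3-(benzyloxy)-4,5-dimethoxyphenyl]-1-[2,3,4-tris(benzyloxy)-5-methoxyphenyl]prop-2-en-1-one | COc1cc(C(=O)/C=C/c2cc(OC)c(OC)c(OCc3ccccc3)c2)c(OCc2ccccc2)c(OCc2ccccc2)c1OCc1ccccc1
A5 | direct plan | 2-[3-(benzyloxy)-4,5-dimethoxyphenyl]-3,3-dimethoxy-1-[2,3,4-tris(benzyloxy)-5-methoxyphenyl]propan-1-one (racemic) | COc1cc(C(=O)C(C(OC)OC)c2cc(OC)c(OC)c(OCc3ccccc3)c2)c(OCc2ccccc2)c(OCc2ccccc2)c1OCc1ccccc1
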